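**Plan**

1. Enabling feature: ring A (C1 bearing the ester carbonyl, C2–OMe, C3–H, C4–OMe, C5–H, C6–pentyl) is a 2,6-disubstituted 4-methoxybenzoate. Its C4(OMe)–C5(H) pair maps onto 1,1-dimethoxyethene, and C1, C2, C3, C6 map onto C5, C4, C3, C6 of a 4-methoxy-6-pentyl-2-pyrone-5-carboxylate.
2. Retrosynthesis: remove the three benzyl groups, then cut ring A bonds C3–C4 and C5–C6 (cycloaddition, then loss of CO2 and MeOH), then the ester C(=O)–O bond between the pyrone acid and the ring B phenol. The pyrone is then cut at its lactone C–O bond and its C-acyl bond (hexanoyl chloride plus dibenzyl 3-oxopentanedioate).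
3. Forward, ring B: divarinol is bought, receives its third oxygen by lithiation between the two ether oxygens, and its carboxyl by formylation and oxidation (steps 1–7).
4. Forward, ring A: the pyrone closes by enol lactonisation (steps 8–11), esterification joins the halves (step 12), ring A is formed last on the finished ester (step 13), and hydrogenolysis ends the route (step 14).
5. Stereochemistry: the target has no stereocentre; the two bridgehead centres of the transient cycloadduct vanish on aromatisation.

Key step: step 13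

Assumption: dibenzyl 3-oxopentanedioate and 1,1-dimethoxyethene are taken as catalogue compounds (the latter freshly distilled); all pyrones are numbered as pyran-2-ones (O1, C2=O, C3 to C6).

**Route**

Step 1
Reactants: 1 5-propylbenzene-1,3-diol (divarinol)
Product: 2 1,3-bis(benzyloxy)-5-propylbenzene
Conditions: BnBr, K2CO3, DMF, rt → 50 °C
Reagents that add atoms: benzyl bromide, BrCc1ccccc1
Why: Williamson ether synthesis on both phenols of the symmetric resorcinol, the standard entry to dibenzyl ethers of 5-alkylresorcinols, should give the diether with O-alkylation favoured in DMF.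

Step 2
Reactants: 2 1,3-bis(benzyloxy)-5-propylbenzene
Product: 5 2,6-bis(benzyloxy)-4-propylphenol, via aryllithium 3 (not isolated), via dimethyl arylboronate 4 (not isolated)
Conditions: n-BuLi, THF, 0 °C; B(OMe)3, −78 °C → rt; 30% H2O2, AcOH, 0 °C → rt
Reagents that add atoms: hydrogen peroxide, OO
Why: Directed ortho-metalation removes the ring proton flanked by the two alkoxy groups, and borate trapping followed by oxidative C–B to C–O migration is the standard hydroxylation of a 1,3-dialkoxybenzene between its oxygens, the low temperature holding back deprotonation at the benzylic OCH2 groups.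

Step 3
Reactants: 5 2,6-bis(benzyloxy)-4-propylphenol
Product: 6 2,6-bis(benzyloxy)-4-propylphenyl acetate
Conditions: Ac2O, pyridine, DMAP (cat.), CH2Cl2, rt
Reagents that add atoms: acetic anhydride, CC(=O)OC(C)=O
Why: DMAP-catalysed acetylation (nucleophilic acyl substitution) masks the central phenol as an ester that is orthogonal to the benzyl groups and can later be removed by mild methanolysis.

Step 4
Reactants: 6 2,6-bis(benzyloxy)-4-propylphenyl acetate
Product: 8 2,6-bis(benzyloxy)-3-formyl-4-propylphenyl acetate, via aryl iminium chloride 7 (not isolated)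
Conditions: POCl3, DMF, 75 °C; then aq. NaOAc, rt
Reagents that add atoms: N,N-dimethylformamide, CN(C)C=O; water, O
Why: Vilsmeier–Haack formylation should occur at one of the two equivalent free positions, each ortho to one benzyloxy group and para to the other as in the well-known formylation of 3,4,5-trialkoxytoluenes, so that symmetry allows only one regioisomer.

Step 5
Reactants: 8 2,6-bis(benzyloxy)-3-formyl-4-propylphenyl acetate
Product: 9 3-acetoxy-2,4-bis(benzyloxy)-6-propylbenzoic acid
Conditions: NaClO2, NaH2PO4, 2-methyl-2-butene, t-BuOH/THF/H2O, rt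
Reagents that add atoms: sodium chlorite, [Na+].[O-]Cl=O
Why: Pinnick oxidation converts hindered electron-rich benzaldehydes into the acids while 2-methyl-2-butene traps the hypochlorite, so the benzyl ethers, the aryl acetate and the ring should remain untouched.

Step 6
Reactants: 9 3-acetoxy-2,4-bis(benzyloxy)-6-propylbenzoic acid
Product: 10 benzyl 3-acetoxy-2,4-bis(benzyloxy)-6-propylbenzoate
Conditions: BnBr, KHCO3, DMF, rt → 40 °C
Reagents that add atoms: benzyl bromide, BrCc1ccccc1
Why: Carboxylate O-alkylation is an SN2 reaction at the benzylic carbon of the bromide and is therefore indifferent to the two ortho substituents of the acid, while KHCO3 is too weak a base to cleave the aryl acetate.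

Step 7
Reactants: 10 benzyl 3-acetoxy-2,4-bis(benzyloxy)-6-propylbenzoate
Product: 11 benzyl 2,4-bis(benzyloxy)-3-hydroxy-6-propylbenzoate
Conditions: K2CO3 (0.2 equiv), MeOH/THF, 0 °C → rt
Reagents that add atoms: none
Why: Base-catalysed transesterification (Zemplén-type methanolysis) should remove the phenolic acetate far faster than the di-ortho-substituted benzyl benzoate can exchange, which frees only the central phenol.

Step 8
Reactants: 12 dibenzyl 3-oxopentanedioate; 13 hexanoyl chloride
Product: 14 dibenzyl 2-hexanoyl-3-oxopentanedioate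
Conditions: MgCl2, pyridine, CH2Cl2, 0 °C → rt; 1 M HCl work-up
Reagents that add atoms: none
Why: Magnesium-chelate C-acylation of a 1,3-dicarbonyl compound should stop after one acylation on carbon, because the tricarbonyl product stays locked as its chelate until the acidic work-up.

Step 9
Reactants: 14 dibenzyl 2-hexanoyl-3-oxopentanedioate
Product: 15 benzyl 4-hydroxy-2-oxo-6-pentyl-2H-pyran-5-carboxylate
Conditions: DBU, toluene, 90 °C; 1 M HCl work-up
Reagents that add atoms: none
Why: Enol lactonisation of a 3,5-dioxo ester with DBU is the standard route to 4-hydroxy-2-pyrones, and here the enolate oxygen of the hexanoyl ketone can reach only the distal ester in a six-membered closure, expelling benzyl alcohol and keeping the C5 benzyl ester.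

Step 10
Reactants: 15 benzyl 4-hydroxy-2-oxo-6-pentyl-2H-pyran-5-carboxylate
Product: 16 benzyl 4-methoxy-2-oxo-6-pentyl-2H-pyran-5-carboxylate
Conditions: Me2SO4, K2CO3, acetone, reflux
Reagents that add atoms: dimethyl sulfate, COS(=O)(=O)OC
Why: O-alkylation of the vinylogous acid with dimethyl sulfate and K2CO3 in acetone is the standard method that delivers the 4-methoxy-2-pyrone and not the 2-methoxy-4-pyrone isomer.

Step 11
Reactants: 16 benzyl 4-methoxy-2-oxo-6-pentyl-2H-pyran-5-carboxylate
Product: 17 4-methoxy-2-oxo-6-pentyl-2H-pyran-5-carboxylic acid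
Conditions: H2 (1 atm), 10% Pd/C, EtOAc, rt
Reagents that add atoms: none
Why: Hydrogenolysis of the benzyl ester at atmospheric pressure should be much faster than reduction of the fully substituted push–pull double bonds of the pyrone, and it avoids any base that would open the lactone.

Step 12
Reactants: 17 4-methoxy-2-oxo-6-pentyl-2H-pyran-5-carboxylic acid; 11 benzyl 2,4-bis(benzyloxy)-3-hydroxy-6-propylbenzoate
Product: 19 benzyl 2,4-bis(benzyloxy)-3-[(4-methoxy-2-oxo-6-pentyl-2H-pyran-5-carbonyl)oxy]-6-propylbenzoate, via pyrone acid chloride 18 (not isolated)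
Conditions: (COCl)2, DMF (cat.), CH2Cl2, 0 °C → rt, evaporate; then 11, Et3N, DMAP (cat.), CH2Cl2, 0 °C → rt
Reagents that add atoms: none
Why: Acid chloride formation followed by DMAP-catalysed acylation of the phenol (nucleophilic acyl substitution) is the usual answer to a di-ortho-substituted acid that carbodiimide coupling handles poorly, and the acid has no α-hydrogen from which a ketene could form.

Step 13
Reactants: 19 benzyl 2,4-bis(benzyloxy)-3-[(4-methoxy-2-oxo-6-pentyl-2H-pyran-5-carbonyl)oxy]-6-propylbenzoate; 20 1,1-dimethoxyethene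
Product: 23 benzyl 2,4-bis(benzyloxy)-3-[(2,4-dimethoxy-6-pentylbenzoyl)oxy]-6-propylbenzoate, via bicyclic lactone adduct 21 (not isolated), via trimethoxycyclohexadiene ester 22 (not isolated)
Conditions: 20 (excess), toluene, sealed tube, 130 °C
Reagents that add atoms: none
Why: The electron-rich alkene adds to the pyrone diene (pyrone C3=C4–C5=C6) in an inverse-electron-demand (4+2) cycloaddition, its nucleophilic CH2 bonding to pyrone C6 (the β-carbon of the C5 acrylate unit) and its acetal carbon to pyrone C3, which forms ring A bonds C5–C6 and C3–C4 and gives the bridged lactone 21. Retro-(4+2) loss of CO2 from 21 gives diene 22, and 1,2-elimination of methanol from its ketal aromatises ring A. The closest known reaction type is the conversion of 2-pyrone-5-carboxylates (coumalates and their 4,6-disubstituted analogues) into 4-alkoxybenzoates with ketene acetals. Ring A, the only ring formed, closes by this intermolecular (4+2) cycloaddition, and the two bridgehead stereocentres of 21 are transient, so no stereocentre has to be controlled. The step needs one regiochemistry (new OMe para to the ester, new CH beside the pentyl carbon), and the polarisation of the pyrone secures it: C6 is the electrophilic terminus, while C3, α to the lactone carbonyl and β to the 4-methoxy enol ether, pairs with the oxocarbenium-like acetal carbon. Full benzyl protection of ring B leaves no acidic proton to destroy the ketene acetal, and the aryl ester, more electron-withdrawing than an alkyl ester, partly offsets the deactivation by the 4-methoxy group, although heating in a sealed tube is still expected to be needed.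

Step 14
Reactants: 23 benzyl 2,4-bis(benzyloxy)-3-[(2,4-dimethoxy-6-pentylbenzoyl)oxy]-6-propylbenzoate
Product: 24 2,4-dihydroxy-3-[(2,4-dimethoxy-6-pentylbenzoyl)oxy]-6-propylbenzoic acid (CNP0506872.0)
Conditions: H2 (1 atm), 10% Pd/C, EtOAc, rt
Reagents that add atoms: none
Why: Hydrogenolysis over Pd/C cleaves the two benzyl ethers and the benzyl ester under neutral conditions that leave the hindered depside ester and the aryl methyl ethers intact, as is usual for the last step of a depside synthesis.

**Compound list**

1 | 5-propylbenzene-1,3-diol (divarinol) | CCCc1cc(O)cc(O)c1 | starting material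
2 | 1,3-bis(benzyloxy)-5-propylbenzene | CCCc1cc(OCc2ccccc2)cc(OCc2ccccc2)c1 | intermediate
3 | [2,6-bis(benzyloxy)-4-propylphenyl]lithium (not isolated) | [Li]c1c(OCc2ccccc2)cc(CCC)cc1OCc1ccccc1 | intermediate
4 | dimethyl [2,6-bis(benzyloxy)-4-propylphenyl]boronate (not isolated) | COB(OC)c1c(OCc2ccccc2)cc(CCC)cc1OCc1ccccc1 | intermediate
5 | 2,6-bis(benzyloxy)-4-propylphenol | CCCc1cc(OCc2ccccc2)c(O)c(OCc2ccccc2)c1 | intermediate
6 | 2,6-bis(benzyloxy)-4-propylphenyl acetate | CCCc1cc(OCc2ccccc2)c(OC(C)=O)c(OCc2ccccc2)c1 | intermediate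
7 | N-{[3-acetoxy-2,4-bis(benzyloxy)-6-propylphenyl]methylidene}-N-methylmethanaminium chloride (not isolated) | CCCc1cc(OCc2ccccc2)c(OC(C)=O)c(OCc2ccccc2)c1C=[N+](C)C.[Cl-] | intermediate
8 | 2,6-bis(benzyloxy)-3-formyl-4-propylphenyl acetate | CCCc1cc(OCc2ccccc2)c(OC(C)=O)c(OCc2ccccc2)c1C=O | intermediate
9 | 3-acetoxy-2,4-bis(benzyloxy)-6-propylbenzoic acid | CCCc1cc(OCc2ccccc2)c(OC(C)=O)c(OCc2ccccc2)c1C(=O)O | intermediate
10 | benzyl 3-acetoxy-2,4-bis(benzyloxy)-6-propylbenzoate | CCCc1cc(OCc2ccccc2)c(OC(C)=O)c(OCc2ccccc2)c1C(=O)OCc1ccccc1 | intermediate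
11 | benzyl 2,4-bis(benzyloxy)-3-hydroxy-6-propylbenzoate (ring B phenol) | CCCc1cc(OCc2ccccc2)c(O)c(OCc2ccccc2)c1C(=O)OCc1ccccc1 | intermediate
12 | dibenzyl 3-oxopentanedioate | O=C(CC(=O)OCc1ccccc1)CC(=O)OCc1ccccc1 | starting material
13 | hexanoyl chloride | CCCCCC(=O)Cl | starting material
14 | dibenzyl 2-hexanoyl-3-oxopentanedioate | CCCCCC(=O)C(C(=O)OCc1ccccc1)C(=O)CC(=O)OCc1ccccc1 | intermediate
15 | benzyl 4-hydroxy-2-oxo-6-pentyl-2H-pyran-5-carboxylate | CCCCCc1oc(=O)cc(O)c1C(=O)OCc1ccccc1 | intermediate
16 | benzyl 4-methoxy-2-oxo-6-pentyl-2H-pyran-5-carboxylate | CCCCCc1oc(=O)cc(OC)c1C(=O)OCc1ccccc1 | intermediate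
17 | 4-methoxy-2-oxo-6-pentyl-2H-pyran-5-carboxylic acid | CCCCCc1oc(=O)cc(OC)c1C(=O)O | intermediate
18 | 4-methoxy-2-oxo-6-pentyl-2H-pyran-5-carbonyl chloride (not isolated) | CCCCCc1oc(=O)cc(OC)c1C(=O)Cl | intermediate
19 | benzyl 2,4-bis(benzyloxy)-3-[(4-methoxy-2-oxo-6-pentyl-2H-pyran-5-carbonyl)oxy]-6-propylbenzoate | CCCCCc1oc(=O)cc(OC)c1C(=O)Oc1c(OCc2ccccc2)cc(CCC)c(C(=O)OCc2ccccc2)c1OCc1ccccc1 | intermediate
20 | 1,1-dimethoxyethene | C=C(OC)OC | starting material
21 | 2,6-bis(benzyloxy)-3-[(benzyloxy)carbonyl]-4-propylphenyl 5,8,8-trimethoxy-3-oxo-1-pentyl-2-oxabicyclo[2.2.2]oct-5-ene-6-carboxylate (racemic, not isolated) | CCCCCC12CC(OC)(OC)C(C(=O)O1)C(OC)=C2C(=O)Oc1c(OCc2ccccc2)cc(CCC)c(C(=O)OCc2ccccc2)c1OCc1ccccc1 | intermediate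
22 | 2,6-bis(benzyloxy)-3-[(benzyloxy)carbonyl]-4-propylphenyl 4,4,6-trimethoxy-2-pentylcyclohexa-1,5-diene-1-carboxylate (not isolated) | CCCCCC1=C(C(=O)Oc2c(OCc3ccccc3)cc(CCC)c(C(=O)OCc3ccccc3)c2OCc2ccccc2)C(OC)=CC(OC)(OC)C1 | intermediate
23 | benzyl 2,4-bis(benzyloxy)-3-[(2,4-dimethoxy-6-pentylbenzoyl)oxy]-6-propylbenzoate | CCCCCc1cc(OC)cc(OC)c1C(=O)Oc1c(OCc2ccccc2)cc(CCC)c(C(=O)OCc2ccccc2)c1OCc1ccccc1 | intermediate
24 | 2,4-dihydroxy-3-[(2,4-dimethoxy-6-pentylbenzoyl)oxy]-6-propylbenzoic acid (CNP0506872.0) | CCCCCc1cc(OC)cc(OC)c1C(=O)Oc1c(O)cc(CCC)c(C(=O)O)c1O | target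

**Step count**

Total: 14 steps. Longest linear sequence: 10 steps (steps 1–7, 12, 13, 14); the pyrone branch (steps 8–11) is 4 steps.

**Steps most likely to fail**

Step 13. The 4-methoxy group makes the pyrone a weak electrophile, so the ketene acetal may oligomerise, or add to C6 without closing the ring, before cycloaddition is complete. The fallback sets out from 11 and comes back at 23, taking ring A ready-made instead of building it on the ester. Bought 1,3-dimethoxy-5-pentylbenzene F1 should undergo Vilsmeier–Haack formylation (POCl3, DMF) to 2,4-dimethoxy-6-pentylbenzaldehyde F2. Pinnick oxidation (NaClO2, NaH2PO4, 2-methyl-2-butene) should then give 2,4-dimethoxy-6-pentylbenzoic acid F3. Activated with trifluoroacetic anhydride in toluene at room temperature (acylium-type esterification of an electron-rich 2,6-disubstituted benzoic acid), F3 should acylate phenol 11 and give 23 directly.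

Step 12. Acylation of the hindered phenol by the hindered acid chloride may stall, and the phenoxide or DMAP may instead add to the pyrone ring and open it. The fallback sets out from 16 and comes back at 23, reversing the order of ring A formation and esterification. Benzyl ester 16, heated with 20 as in step 13, should give benzyl 2,4-dimethoxy-6-pentylbenzoate F4 by the same cycloaddition, loss of CO2 and loss of methanol on a substrate that tolerates more forcing conditions. Hydrogenolysis (H2, Pd/C) should then give 2,4-dimethoxy-6-pentylbenzoic acid F3. Unlike the pyrone acid, its electron-rich aroyl group can be activated with trifluoroacetic anhydride and joined to 11 to give 23.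

Step 2. Deprotonation at a benzylic OCH2 group followed by [1,2]-Wittig rearrangement may compete with ring lithiation. The fallback sets out from 1 and comes back at 11, introducing the carboxyl first and the third oxygen by a Dakin-type oxidation:
- Divarinol 1 is carboxylated with MeOMgOCO2Me in DMF (Kolbe–Schmitt-type) to 2,4-dihydroxy-6-propylbenzoic acid F5.
- Esterification with benzyl bromide and KHCO3 gives benzyl 2,4-dihydroxy-6-propylbenzoate F6.
- Rieche formylation (Cl2CHOMe, TiCl4) between the two hydroxyls gives benzyl 3-formyl-2,4-dihydroxy-6-propylbenzoate F7; any 5-formyl isomer would have to be separated.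
- Dibenzylation with benzyl bromide and K2CO3 gives benzyl 2,4-bis(benzyloxy)-3-formyl-6-propylbenzoate F8.
- Baeyer–Villiger oxidation with mCPBA gives the formate, benzyl 2,4-bis(benzyloxy)-3-(formyloxy)-6-propylbenzoate F9.
- Methanolysis (K2CO3, MeOH) of F9 gives 11.

**Further compounds**

F1 | step 13 | 1,3-dimethoxy-5-pentylbenzene (bought) | CCCCCc1cc(OC)cc(OC)c1
F2 | step 13 | 2,4-dimethoxy-6-pentylbenzaldehyde | CCCCCc1cc(OC)cc(OC)c1C=O
F3 | step 13 | 2,4-dimethoxy-6-pentylbenzoic acid | CCCCCc1cc(OC)cc(OC)c1C(=O)O
F4 | step 12 | benzyl 2,4-dimethoxy-6-pentylbenzoate | CCCCCc1cc(OC)cc(OC)c1C(=O)OCc1ccccc1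
F5 | step 2 | 2,4-dihydroxy-6-propylbenzoic acid | CCCc1cc(O)cc(O)c1C(=O)O
F6 | step 2 | benzyl 2,4-dihydroxy-6-propylbenzoate | CCCc1cc(O)cc(O)c1C(=O)OCc1ccccc1
F7 | step 2 | benzyl 3-formyl-2,4-dihydroxy-6-propylbenzoate | CCCc1cc(O)c(C=O)c(O)c1C(=O)OCc1ccccc1
F8 | step 2 | benzyl 2,4-bis(benzyloxy)-3-formyl-6-propylbenzoate | CCCc1cc(OCc2ccccc2)c(C=O)c(OCc2ccccc2)c1C(=O)OCc1ccccc1
F9 | step 2 | benzyl 2,4-bis(benzyloxy)-3-(formyloxy)-6-propylbenzoate | CCCc1cc(OCc2ccccc2)c(OC=O)c(OCc2ccccc2)c1C(=O)OCc1ccccc1
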